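**Plan**

Rings: A = 3,5-dihydroxyphenoxy group on the outer dioxin benzo ring B; C = central ring shared by dioxin and furan; D = outer furan benzo ring; E = 3,5-dihydroxyphenoxy group on ring D.
Enabling feature: in ring B the hydroxyl carbon beside O–ring A and the dioxin carbon beside the other hydroxyl carbon are para, and the two adjacent carbons between them bear O–ring A and the dioxin oxygen that leads to C2 of ring C, so ring B is a masked 2,3-dioxy-1,4-benzoquinone.
Cuts: the dioxin C–O bond at the bay carbon C1 of ring C (copper closure onto a bromide); the two neighbouring aryl–O bonds on ring B (to ring A and to O–C2 of ring C), both made in one pot on 2,3-dibromo-5-methoxy-1,4-benzoquinone; the furan of rings C/D at C9a–C9b and C4a–O (quinone–phenol condensation); the ring D–O–ring E ether (Ullmann).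
Forward: 5-bromovanillin gives one bromoquinone used twice (ring C directly, ring B after HBr addition); the ring D–E phenol is built; the furan closes to join rings C and D; ring B is attached together with ring A; reduction and dioxin closure complete the pentacycle; eight methyl ethers are cleaved last.
Stereochemistry: none to set; the target is achiral and has no stereocentre.

Key step: step 10

Assumption: in the acid-mediated furan formation the aryloxyphenol is taken to react through its carbon ortho to the free hydroxyl, since only that adduct can close the furan; dibenzofuran positions follow dibenzo[b,d]furan numbering (O = 5, bay carbons 1 and 9).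

**Route**

Step 1
Reactants: 1 5-bromovanillin (3-bromo-4-hydroxy-5-methoxybenzaldehyde)
Product: 2 2-bromo-6-methoxybenzene-1,4-diol
Conditions: 30% aq. H2O2, NaOH, THF–H2O, 0 °C to rt, N2; then HCl
Reagents that add atoms: hydrogen peroxide, OO
Why: Dakin oxidation of a para-hydroxybenzaldehyde; hydroperoxide adds to the aldehyde, the electron-rich aryl group migrates to oxygen and the formate is hydrolysed in the basic medium.

Step 2
Reactants: 2 2-bromo-6-methoxybenzene-1,4-diol
Product: 3 2-bromo-6-methoxy-1,4-benzoquinone
Conditions: NaIO4, CH2Cl2–H2O, rt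
Reagents that add atoms: none
Why: Periodate oxidation of a hydroquinone to the p-quinone, a clean two-electron oxidation with no other oxidisable group present.

Step 3
Reactants: 3 2-bromo-6-methoxy-1,4-benzoquinone
Product: 4 2,3-dibromo-5-methoxybenzene-1,4-diol
Conditions: HBr (33% in AcOH), CH2Cl2, 0 °C
Reagents that add atoms: hydrogen bromide, Br
Why: Hydrohalogenation of a quinone (1,4-addition of HBr, then enolisation); the methoxy group makes the C4 carbonyl a vinylogous ester, so bromide should add at C3, β to the C1 carbonyl and next to the bromine-bearing carbon, the usual site for halide addition to a 2-haloquinone.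

Step 4
Reactants: 4 2,3-dibromo-5-methoxybenzene-1,4-diol
Product: 5 2,3-dibromo-5-methoxy-1,4-benzoquinone
Conditions: NaIO4, CH2Cl2–H2O, rt
Reagents that add atoms: none
Why: Periodate oxidation of the hydroquinone to the quinone; the work-up after step 3 removes HBr, so no bromine is generated that could attack the enol ether carbon.

Step 5
Reactants: 6 2-hydroxy-4,6-dimethoxybenzaldehyde
Product: 7 2-(benzyloxy)-4,6-dimethoxybenzaldehyde
Conditions: BnBr, K2CO3, DMF, 60 °C
Reagents that add atoms: benzyl bromide, BrCc1ccccc1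
Why: Williamson ether synthesis on the only phenol; the benzyl group masks the oxygen that later becomes the furan oxygen.

Step 6
Reactants: 7 2-(benzyloxy)-4,6-dimethoxybenzaldehyde
Product: 9 2-(benzyloxy)-4,6-dimethoxyphenol, via aryl formate 8 (not isolated)
Conditions: mCPBA (1.1 equiv), CH2Cl2, 0 °C to rt; then K2CO3 (cat.), MeOH, rt, N2
Reagents that add atoms: mCPBA (3-chloroperoxybenzoic acid), OOC(=O)c1cccc(Cl)c1
Why: Baeyer–Villiger oxidation of a 2,4,6-trialkoxybenzaldehyde, in which the electron-rich aryl group migrates, followed by methanolysis of the formate.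

Step 7
Reactants: 9 2-(benzyloxy)-4,6-dimethoxyphenol; 10 1-iodo-3,5-dimethoxybenzene
Product: 11 1-(benzyloxy)-2-(3,5-dimethoxyphenoxy)-3,5-dimethoxybenzene
Conditions: CuI (10 mol%), picolinic acid (20 mol%), K3PO4, DMSO, 90 °C, Ar
Reagents that add atoms: none
Why: Ullmann diaryl ether synthesis; the copper–picolinate system couples di-ortho-substituted phenols with aryl iodides, and the inert atmosphere protects the electron-rich phenol.

Step 8
Reactants: 11 1-(benzyloxy)-2-(3,5-dimethoxyphenoxy)-3,5-dimethoxybenzene
Product: 12 2-(3,5-dimethoxyphenoxy)-3,5-dimethoxyphenol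
Conditions: H2 (1 atm), Pd/C, EtOAc–MeOH, rt
Reagents that add atoms: none
Why: Hydrogenolysis of the benzyl ether; diaryl and methyl ethers are inert and no halogen is present at this stage.

Step 9
Reactants: 3 2-bromo-6-methoxy-1,4-benzoquinone; 12 2-(3,5-dimethoxyphenoxy)-3,5-dimethoxyphenol
Product: 14 1-bromo-6-(3,5-dimethoxyphenoxy)-3,7,9-trimethoxydibenzo[b,d]furan-2-ol, via arylhydroquinone 13 (not isolated)
Conditions: TsOH·H2O (20 mol%), toluene, 3 added slowly to 12 (1.1 equiv), rt; then 80 °C, 4 Å MS
Reagents that add atoms: none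
Why: Acid-mediated condensation of a quinone with an electron-rich phenol to a 2-hydroxydibenzofuran: the ring D carbon ortho to the hydroxyl (guided by hydrogen bonding to the quinone carbonyl and less crowded than the para carbon between two methoxy groups) adds to C3 of the quinone, the position β to the carbonyl that the methoxy group does not deactivate, and hydroquinone 13 then closes the furan by loss of water through the keto tautomer of the phloroglucinol-type ring.

Step 10
Reactants: 5 2,3-dibromo-5-methoxy-1,4-benzoquinone; 15 3,5-dimethoxyphenol; 14 1-bromo-6-(3,5-dimethoxyphenoxy)-3,7,9-trimethoxydibenzo[b,d]furan-2-ol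
Product: 17 2-(3,5-dimethoxyphenoxy)-3-{[1-bromo-6-(3,5-dimethoxyphenoxy)-3,7,9-trimethoxydibenzo[b,d]furan-2-yl]oxy}-5-methoxy-1,4-benzoquinone, via bromo(aryloxy)quinone 16 (not isolated)
Conditions: Cs2CO3 (2.5 equiv), MeCN, −20 °C, 15 (1.0 equiv) added over 1 h; then 14 (1.05 equiv), rt to 45 °C, Ar, dark
Reagents that add atoms: none
Why: Each C–O bond forms by conjugate addition of a caesium phenoxide to a bromine-bearing enone carbon of the quinone followed by loss of bromide, the addition–elimination known for stepwise replacement of the halogens of 2,3-dihalo-1,4-quinones by two different phenoxides. No ring closes and no stereocentre arises. The selectivity needed is which bromine leaves first: the 5-methoxy group turns the C1 carbonyl into a vinylogous ester, so the oxide of 15 should attack C2, the β-carbon of the still ketone-like C4 enone, which is the carbon that must carry ring A. The new aryloxy group damps the quinone, so a second molecule of 15 should not be taken up at −20 °C, and the slower displacement at C3 is left to the oxide of 14, which has no free ortho or para carbon and can react only through oxygen. Adding the small, poorly oxidisable phenoxide first also means that the hindered, electron-rich oxide of 14 meets the less oxidising monoether and not the dibromoquinone. Attack of that oxide at C2 should be unproductive, because the tetrahedral adduct expels the bulkier and more acidic dibenzofuranoxide again.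

Step 11
Reactants: 17 diaryloxyquinone from step 10
Product: 18 2-(3,5-dimethoxyphenoxy)-3-{[1-bromo-6-(3,5-dimethoxyphenoxy)-3,7,9-trimethoxydibenzo[b,d]furan-2-yl]oxy}-5-methoxybenzene-1,4-diol
Conditions: Na2S2O4, EtOAc–H2O, rt, Ar
Reagents that add atoms: none
Why: Dithionite reduction of a quinone to its hydroquinone; aryl bromide and ethers are untouched, and the former C4 carbonyl oxygen becomes the phenol that will close the dioxin.

Step 12
Reactants: 18 hydroquinone from step 11
Product: 19 phlorofucofuroeckol A octamethyl ether with the ring B hydroxyl beside the ring A ether free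
Conditions: CuI (30 mol%), 2,2,6,6-tetramethylheptane-3,5-dione (60 mol%), Cs2CO3 (3 equiv), degassed NMP, 120 °C, Ar
Reagents that add atoms: none
Why: Intramolecular Ullmann ether synthesis, as in the standard route from 2-(2-bromophenoxy)phenols to dibenzo-1,4-dioxins; the phenoxide flanked by the dibenzofuranyloxy and methoxy groups displaces the bay bromide of ring C in a six-membered closure, whereas the other hydroxyl could only form a seven-membered ring.

Step 13
Reactants: 19 monohydroxy octamethyl ether from step 12
Product: 20 phlorofucofuroeckol A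
Conditions: BBr3 (excess), CH2Cl2, −78 °C to rt; then MeOH–H2O, Ar
Reagents that add atoms: none
Why: Lewis-acid cleavage of aryl methyl ethers with BBr3; diaryl ether, dioxin and furan C–O bonds are inert, so all eight methyl groups should be removed without skeletal change.

**Compound list**

1 | 5-bromovanillin | COc1cc(C=O)cc(Br)c1O | starting material
2 | 2-bromo-6-methoxybenzene-1,4-diol | COc1cc(O)cc(Br)c1O | intermediate
3 | 2-bromo-6-methoxy-1,4-benzoquinone | COC1=CC(=O)C=C(Br)C1=O | intermediate
4 | 2,3-dibromo-5-methoxybenzene-1,4-diol | COc1cc(O)c(Br)c(Br)c1O | intermediate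
5 | 2,3-dibromo-5-methoxy-1,4-benzoquinone | COC1=CC(=O)C(Br)=C(Br)C1=O | intermediate
6 | 2-hydroxy-4,6-dimethoxybenzaldehyde | COc1cc(O)c(C=O)c(OC)c1 | starting material
7 | 2-(benzyloxy)-4,6-dimethoxybenzaldehyde | COc1cc(OCc2ccccc2)c(C=O)c(OC)c1 | intermediate
8 | 2-(benzyloxy)-4,6-dimethoxyphenyl formate (not isolated) | COc1cc(OCc2ccccc2)c(OC=O)c(OC)c1 | intermediate
9 | 2-(benzyloxy)-4,6-dimethoxyphenol | COc1cc(OCc2ccccc2)c(O)c(OC)c1 | intermediate
10 | 1-iodo-3,5-dimethoxybenzene | COc1cc(I)cc(OC)c1 | starting material
11 | 1-(benzyloxy)-2-(3,5-dimethoxyphenoxy)-3,5-dimethoxybenzene | COc1cc(OCc2ccccc2)c(Oc2cc(OC)cc(OC)c2)c(OC)c1 | intermediate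
12 | 2-(3,5-dimethoxyphenoxy)-3,5-dimethoxyphenol | COc1cc(O)c(Oc2cc(OC)cc(OC)c2)c(OC)c1 | intermediate
13 | 3-bromo-2-[3-(3,5-dimethoxyphenoxy)-2-hydroxy-4,6-dimethoxyphenyl]-5-methoxybenzene-1,4-diol (not isolated) | COc1cc(O)c(-c2c(O)c(Oc3cc(OC)cc(OC)c3)c(OC)cc2OC)c(Br)c1O | intermediate
14 | 1-bromo-6-(3,5-dimethoxyphenoxy)-3,7,9-trimethoxydibenzo[b,d]furan-2-ol | COc1cc2oc3c(Oc4cc(OC)cc(OC)c4)c(OC)cc(OC)c3c2c(Br)c1O | intermediate
15 | 3,5-dimethoxyphenol | COc1cc(O)cc(OC)c1 | starting material
16 | 3-bromo-2-(3,5-dimethoxyphenoxy)-5-methoxy-1,4-benzoquinone (not isolated) | COC1=CC(=O)C(Oc2cc(OC)cc(OC)c2)=C(Br)C1=O | intermediate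
17 | 2-(3,5-dimethoxyphenoxy)-3-{[1-bromo-6-(3,5-dimethoxyphenoxy)-3,7,9-trimethoxydibenzo[b,d]furan-2-yl]oxy}-5-methoxy-1,4-benzoquinone | COC1=CC(=O)C(Oc2cc(OC)cc(OC)c2)=C(Oc2c(OC)cc3oc4c(Oc5cc(OC)cc(OC)c5)c(OC)cc(OC)c4c3c2Br)C1=O | intermediate
18 | 2-(3,5-dimethoxyphenoxy)-3-{[1-bromo-6-(3,5-dimethoxyphenoxy)-3,7,9-trimethoxydibenzo[b,d]furan-2-yl]oxy}-5-methoxybenzene-1,4-diol | COc1cc(O)c(Oc2cc(OC)cc(OC)c2)c(Oc2c(OC)cc3oc4c(Oc5cc(OC)cc(OC)c5)c(OC)cc(OC)c4c3c2Br)c1O | intermediate
19 | phlorofucofuroeckol A octamethyl ether, ring B hydroxyl beside the ring A ether free (benzofuro-fused dibenzodioxin) | COc1cc(OC)cc(Oc2c(O)cc(OC)c3c2Oc2c(OC)cc4oc5c(Oc6cc(OC)cc(OC)c6)c(OC)cc(OC)c5c4c2O3)c1 | intermediate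
20 | phlorofucofuroeckol A | Oc1cc(O)cc(Oc2c(O)cc(O)c3c2Oc2c(O)cc4oc5c(Oc6cc(O)cc(O)c6)c(O)cc(O)c5c4c2O3)c1 | target

**Step count and risks**

Total: 13 steps. Longest linear sequence: 9 steps (6 → 7 → 9 → 11 → 12 → 14 → 17 → 18 → 19 → 20; steps 5–13).

Step 10 (key step). What may go wrong:
- exchange of the ring A aryloxy group at C2 by the incoming dibenzofuranoxide during the slow second displacement, which would scramble the two ether positions;
- stalling of that displacement because the nucleophile is flanked by bromine and methoxy;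
- attack through carbon by the ambident 3,5-dimethoxyphenoxide in the first stage.

Fallback: it sets out from 16, now isolated after the first substitution. Reduction with Na2S2O4 gives 3-bromo-2-(3,5-dimethoxyphenoxy)-5-methoxybenzene-1,4-diol F1, in which ring A is an ordinary diaryl ether that can no longer exchange. F1 and 14 are complementary ortho-bromophenols. Their copper-mediated Ullmann cross-condensation (CuI, 2,2,6,6-tetramethylheptane-3,5-dione, Cs2CO3, NMP, 120 °C, F1 in excess) would form both dioxin C–O bonds without a second quinone substitution. It comes back to the route at 19; the self-condensation products would have to be separated, so this is a lower-yielding route.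

Step 9. What may go wrong:
- C–C bond formation through the ring D carbon para to the hydroxyl (or through ring E), giving an arylhydroquinone that cannot close the furan;
- oxidation of 13 by unreacted quinone, followed by loss of the ring C bromide when the phenol adds to the arylquinone.

Fallback: it sets out from 6 and uses a symmetric resorcinol whose two nucleophilic carbons are equivalent.
- BCl3 (CH2Cl2, −78 to 0 °C) cleaves the methoxy group ortho to the formyl group to give 2,6-dihydroxy-4-methoxybenzaldehyde F2.
- Double benzylation (BnBr, K2CO3, DMF) gives 2,6-bis(benzyloxy)-4-methoxybenzaldehyde F3.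
- Baeyer–Villiger oxidation (mCPBA) gives 2,6-bis(benzyloxy)-4-methoxyphenyl formate F4, and methanolysis gives 2,6-bis(benzyloxy)-4-methoxyphenol F5.
- Ullmann coupling with 10 (CuI, picolinic acid, K3PO4, DMSO) gives 1,3-bis(benzyloxy)-2-(3,5-dimethoxyphenoxy)-5-methoxybenzene F6.
- Hydrogenolysis (H2, Pd/C) gives 2-(3,5-dimethoxyphenoxy)-5-methoxybenzene-1,3-diol F7.
- Condensation of F7 with 3 under the acid conditions of step 9 passes through 3-bromo-2-[3-(3,5-dimethoxyphenoxy)-2,4-dihydroxy-6-methoxyphenyl]-5-methoxybenzene-1,4-diol F8 to 1-bromo-6-(3,5-dimethoxyphenoxy)-3,9-dimethoxydibenzo[b,d]furan-2,7-diol F9.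
- Methylation of the dianion of F9 with one equivalent of MeI (K2CO3, DMF, 0 °C) should take place at the less hindered, more basic 7-oxide and not at the 2-oxide flanked by bromine and methoxy. This comes back to the route at 14.

Step 12. What may go wrong:
- air oxidation of the free hydroquinone back to the quinone under basic copper conditions;
- slow activation of the bay C–Br bond, crowded by the neighbouring aryloxy group and the peri methoxy group, leading to loss of bromine by reduction.

Fallback: it sets out from 18 and replaces copper coupling on the free hydroquinone by protection followed by palladium-catalysed etherification.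
- Benzylation with one equivalent of BnBr (K2CO3, acetone, rt) at the less hindered hydroxyl gives 4-(benzyloxy)-3-(3,5-dimethoxyphenoxy)-2-{[1-bromo-6-(3,5-dimethoxyphenoxy)-3,7,9-trimethoxydibenzo[b,d]furan-2-yl]oxy}-6-methoxyphenol F10.
- Intramolecular aryl ether formation (Pd(OAc)2, 2-(di-tert-butylphosphino)-2',4',6'-triisopropylbiphenyl, K3PO4, toluene, 100 °C) gives the benzyl ether of 19, F11.
- BBr3 then removes the benzyl and all methyl ethers together, coming back to the route at 20.

**Further compounds**

F1 | step 10 | 3-bromo-2-(3,5-dimethoxyphenoxy)-5-methoxybenzene-1,4-diol | COc1cc(O)c(Oc2cc(OC)cc(OC)c2)c(Br)c1O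
F2 | step 9 | 2,6-dihydroxy-4-methoxybenzaldehyde | COc1cc(O)c(C=O)c(O)c1
F3 | step 9 | 2,6-bis(benzyloxy)-4-methoxybenzaldehyde | COc1cc(OCc2ccccc2)c(C=O)c(OCc2ccccc2)c1
F4 | step 9 | 2,6-bis(benzyloxy)-4-methoxyphenyl formate | COc1cc(OCc2ccccc2)c(OC=O)c(OCc2ccccc2)c1
F5 | step 9 | 2,6-bis(benzyloxy)-4-methoxyphenol | COc1cc(OCc2ccccc2)c(O)c(OCc2ccccc2)c1
F6 | step 9 | 1,3-bis(benzyloxy)-2-(3,5-dimethoxyphenoxy)-5-methoxybenzene | COc1cc(OCc2ccccc2)c(Oc2cc(OC)cc(OC)c2)c(OCc2ccccc2)c1
F7 | step 9 | 2-(3,5-dimethoxyphenoxy)-5-methoxybenzene-1,3-diol | COc1cc(O)c(Oc2cc(OC)cc(OC)c2)c(O)c1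
F8 | step 9 | 3-bromo-2-[3-(3,5-dimethoxyphenoxy)-2,4-dihydroxy-6-methoxyphenyl]-5-methoxybenzene-1,4-diol | COc1cc(O)c(-c2c(O)c(Oc3cc(OC)cc(OC)c3)c(O)cc2OC)c(Br)c1O
F9 | step 9 | 1-bromo-6-(3,5-dimethoxyphenoxy)-3,9-dimethoxydibenzo[b,d]furan-2,7-diol | COc1cc2oc3c(Oc4cc(OC)cc(OC)c4)c(O)cc(OC)c3c2c(Br)c1O
F10 | step 12 | 4-(benzyloxy)-3-(3,5-dimethoxyphenoxy)-2-{[1-bromo-6-(3,5-dimethoxyphenoxy)-3,7,9-trimethoxydibenzo[b,d]furan-2-yl]oxy}-6-methoxyphenol | COc1cc(OCc2ccccc2)c(Oc2cc(OC)cc(OC)c2)c(Oc2c(OC)cc3oc4c(Oc5cc(OC)cc(OC)c5)c(OC)cc(OC)c4c3c2Br)c1O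
F11 | step 12 | benzyl ether of 19 (benzyloxy in place of the ring B hydroxyl) | COc1cc(OC)cc(Oc2c(OCc7ccccc7)cc(OC)c3c2Oc2c(OC)cc4oc5c(Oc6cc(OC)cc(OC)c6)c(OC)cc(OC)c5c4c2O3)c1
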